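The oxolane ring (O1, C2–C5) is disconnected at the C4–C5 bond. C5 is benzylic and bound to O1, so a radical is easily made there from a carboxyl group, and the O1–C2–C3 tether holds it within 5-exo reach of an alkene carbon that becomes C4. In one operation, visible-light decarboxylation of an α-alkoxy arylacetic acid and attack on an (E)-alkenyl pinacolboronate close the ring, set C4 and C5 from the aldol-derived C2 and C3 centres, and leave a CH2–B group as the latent C4 hydroxymethyl arm. The precursor is the acyclic benzylic ether of a syn-aldol-derived homoallylic alcohol bearing both O-benzyl guaiacyl rings, a silyloxymethyl group and the boronate.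

Key step: step 10

Remark: oxolanes are numbered O1, C2 (aryl from the aldehyde), C3, C4, C5 (aryl from the arylacetate), which makes the target (2S,3R,4R,5R); the carboxyl-bearing carbon of the cyclisation precursor is carried as both epimers, because the key step makes it planar.

Step 1
Reactants: 1 (4S)-4-benzyl-1,3-oxazolidin-2-one; 2 (E)-but-2-enoyl chloride
Product: 4 (4S)-4-benzyl-3-[(2E)-but-2-enoyl]-1,3-oxazolidin-2-one, via lithiated oxazolidinone 3 (not isolated)
Conditions: n-BuLi, THF, −78 °C; then 2, −78 → 0 °C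
Reagents that add atoms: none
Why: N-acylation of the lithium amide of the auxiliary by the acid chloride is a standard imide synthesis, and the low temperature avoids deconjugation of the crotonyl unit.

Step 2
Reactants: 4 (4S)-4-benzyl-3-[(2E)-but-2-enoyl]-1,3-oxazolidin-2-one; 5 4-(benzyloxy)-3-methoxybenzaldehyde (O-benzylvanillin)
Product: 8 (4S)-4-benzyl-3-{(2S)-2-[(S)-[4-(benzyloxy)-3-methoxyphenyl](hydroxy)methyl]but-3-enoyl}-1,3-oxazolidin-2-one, via boron dienolate 6 (not isolated), via boron aldolate 7 (not isolated)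
Conditions: Bu2BOTf, Et3N, CH2Cl2, −78 → 0 °C; then 5, −78 → 0 °C; pH 7 buffer, MeOH, 30% H2O2, 0 °C
Reagents that add atoms: none
Why: Evans syn-aldol reaction in which soft enolisation at the γ-methyl group gives the (Z)-O-boron dienolate, which should react at its α-carbon through a Zimmerman–Traxler chair on the face away from the benzyl group of the auxiliary, setting the carbinol centre (future C2) and the vinyl-bearing centre (future C3) as the (S,S) syn pair.

Step 3
Reactants: 8 the aldol adduct
Product: 9 (1S,2R)-1-[4-(benzyloxy)-3-methoxyphenyl]-2-ethenylpropane-1,3-diol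
Conditions: LiBH4, THF, H2O (1 equiv), 0 °C
Reagents that add atoms: none
Why: Hydride reduction of the exocyclic imide carbonyl (reductive auxiliary cleavage) should give the primary alcohol and the recoverable auxiliary without touching either stereocentre or the vinyl group.

Step 4
Reactants: 9 (1S,2R)-1-[4-(benzyloxy)-3-methoxyphenyl]-2-ethenylpropane-1,3-diol
Product: 10 (1S,2R)-1-[4-(benzyloxy)-3-methoxyphenyl]-2-{[(tert-butyldimethylsilyl)oxy]methyl}but-3-en-1-ol
Conditions: TBSCl (1.05 equiv), imidazole, CH2Cl2, 0 °C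
Reagents that add atoms: tert-butyldimethylsilyl chloride, CC(C)(C)[Si](C)(C)Cl
Why: Silyl ether formation is expected to be selective for the primary hydroxyl over the hindered secondary benzylic one on steric grounds.

Step 5
Reactants: 10 the silyl ether; 11 2-ethenyl-4,4,5,5-tetramethyl-1,3,2-dioxaborolane (vinylboronic acid pinacol ester)
Product: 12 (1S,2R,3E)-1-[4-(benzyloxy)-3-methoxyphenyl]-2-{[(tert-butyldimethylsilyl)oxy]methyl}-4-(4,4,5,5-tetramethyl-1,3,2-dioxaborolan-2-yl)but-3-en-1-ol
Conditions: 11 (3 equiv), second-generation Hoveyda–Grubbs catalyst RuCl2(H2IMes)(=CH-C6H4-2-OiPr) (5 mol%), CH2Cl2, 40 °C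
Reagents that add atoms: none
Why: Olefin cross-metathesis of a terminal alkene with the vinylboronate is known to tolerate free hydroxyl groups, and the bulky boryl group should direct formation of the (E)-alkenylboronate.

Step 6
Reactants: 13 methyl 2-(4-hydroxy-3-methoxyphenyl)acetate (methyl homovanillate)
Product: 14 methyl 2-[4-(benzyloxy)-3-methoxyphenyl]acetate
Conditions: BnBr, K2CO3, DMF, rt
Reagents that add atoms: benzyl bromide, BrCc1ccccc1
Why: Williamson etherification of the phenoxide should be clean, since K2CO3 is too weak a base to affect the ester.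

Step 7
Reactants: 14 methyl 2-[4-(benzyloxy)-3-methoxyphenyl]acetate
Product: 15 methyl 2-[4-(benzyloxy)-3-methoxyphenyl]-2-diazoacetate
Conditions: 4-acetamidobenzenesulfonyl azide, DBU, MeCN, 0 °C → rt
Reagents that add atoms: 4-acetamidobenzenesulfonyl azide, CC(=O)Nc1ccc(cc1)S(=O)(=O)N=[N+]=[N-]
Why: Regitz diazo transfer to the benzylic methylene of an arylacetate is the standard route to donor/acceptor diazo esters.

Step 8
Reactants: 12 the alkenylboronate alcohol; 15 the diazo ester
Product: 16 methyl (2RS)-2-[4-(benzyloxy)-3-methoxyphenyl]-2-{[(1S,2R,3E)-1-[4-(benzyloxy)-3-methoxyphenyl]-2-{[(tert-butyldimethylsilyl)oxy]methyl}-4-(4,4,5,5-tetramethyl-1,3,2-dioxaborolan-2-yl)but-3-en-1-yl]oxy}acetate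
Conditions: Rh2(OAc)4 (1 mol%), 4 Å MS, CH2Cl2, rt, slow addition of 15 (1.5 equiv)
Reagents that add atoms: none
Why: Rhodium-carbenoid O–H insertion should form the O1–C5 ether bond under neutral conditions without breaking any bond to C2 or C3, and the new centre needs no control because step 10 turns it into a planar radical.

Step 9
Reactants: 16 the ether ester
Product: 18 (2RS)-2-[4-(benzyloxy)-3-methoxyphenyl]-2-{[(1S,2R,3E)-1-[4-(benzyloxy)-3-methoxyphenyl]-2-{[(tert-butyldimethylsilyl)oxy]methyl}-4-(4,4,5,5-tetramethyl-1,3,2-dioxaborolan-2-yl)but-3-en-1-yl]oxy}acetic acid, via lithium carboxylate 17 (not isolated)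
Conditions: LiOH·H2O, THF–H2O (3:1), 0 °C → rt; then 1 M HCl to pH 4, 0 °C
Reagents that add atoms: lithium hydroxide, [Li+].[OH-]
Why: Saponification of the activated α-alkoxy methyl ester should be fast enough at 0 °C to spare the silyl ether and the pinacol boronate, and acidification only to pH 4 protects the benzylic ether.

Step 10
Reactants: 18 the acid (both epimers)
Product: 19 (2S,3R,4S,5R)-2,5-bis[4-(benzyloxy)-3-methoxyphenyl]-3-{[(tert-butyldimethylsilyl)oxy]methyl}-4-[(4,4,5,5-tetramethyl-1,3,2-dioxaborolan-2-yl)methyl]oxolane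
Conditions: Ir[dF(CF3)ppy]2(dtbbpy)PF6 (2 mol%), K2HPO4 (1 equiv), degassed DMF (0.02 M), 450 nm LEDs, 0 °C
Reagents that add atoms: none
Why: K2HPO4 converts the acid into its carboxylate, which the photoexcited trivalent iridium complex oxidises by single-electron transfer; loss of CO2 gives the planar α-alkoxybenzyl radical at C5, which adds to the alkene carbon attached to C3 (the future C4), and the resulting α-boryl radical is reduced by the divalent iridium complex and protonated by H2PO4−, so the step is redox-neutral. The closest known reaction type is the photoredox decarboxylative Giese-type addition of α-oxy acids to alkenylboronic esters with radical–polar crossover, run here intramolecularly in the manner of 2-oxahex-5-enyl radical cyclisations. The oxolane ring is closed in the 5-exo-trig mode, 6-endo attack being disfavoured because it would strike the boron-bearing carbon and forgo the α-boryl-stabilised radical. C4 is set by a chair-like transition state in which the C2 aryl group and the C3 silyloxymethyl group are both pseudo-equatorial, which places the new CH2–B arm trans to the C3 arm and cis to the C2 aryl group. C5 is set because the radical, conjugated with O1, should hold its aryl group anti to C2 about the C5–O1 bond to avoid 1,3-allylic-type strain, which makes that aryl group pseudo-equatorial as well, hence cis to the C4 arm and cis to the C2 aryl group. The step needs both epimers of 18 to converge, which the planar radical secures, and needs facial selectivity at C5, the weakest of the controls, which is why it is run cold and dilute.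

Step 11
Reactants: 19 the boronate
Product: 20 (2S,3R,4R,5R)-2,5-bis[4-(benzyloxy)-3-methoxyphenyl]-3-{[(tert-butyldimethylsilyl)oxy]methyl}-4-(hydroxymethyl)oxolane
Conditions: NaBO3·4H2O, THF–H2O (1:1), rt
Reagents that add atoms: sodium perborate, [Na+].[O-]OB=O
Why: Oxidation of a primary alkyl pinacol boronate by perborate proceeds through 1,2-migration of carbon from boron to oxygen, so the CH2–B group should become the C4 hydroxymethyl group without touching a ring stereocentre.

Step 12
Reactants: 20 the mono-silylated diol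
Product: 21 [(2S,3R,4R,5R)-2,5-bis[4-(benzyloxy)-3-methoxyphenyl]oxolane-3,4-diyl]dimethanol
Conditions: Bu4NF, THF, 0 °C → rt
Reagents that add atoms: none
Why: Fluoride-mediated desilylation frees the C3 hydroxymethyl group under non-acidic conditions, which cannot ionise the benzylic C–O bonds of the ring.

Step 13
Reactants: 21 the dibenzyl ether diol
Product: 22 [(2S,3R,4R,5R)-2,5-bis(4-hydroxy-3-methoxyphenyl)oxolane-3,4-diyl]dimethanol (target)
Conditions: H2 (1 atm), 10% Pd/C, EtOAc–EtOH, rt, stopped at full conversion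
Reagents that add atoms: none
Why: Catalytic hydrogenolysis cleaves aryl benzyl ethers much faster than the hindered secondary benzylic C–O bonds of the oxolane under neutral conditions, so both phenols should be released with the ring intact.

Compound list
1 | (4S)-4-benzyl-1,3-oxazolidin-2-one | O=C1OC[C@H](Cc2ccccc2)N1 | starting material
2 | (E)-but-2-enoyl chloride (crotonyl chloride) | C/C=C/C(Cl)=O | starting material
3 | lithium (4S)-4-benzyl-2-oxo-1,3-oxazolidin-3-ide | [Li+].O=C1OC[C@H](Cc2ccccc2)[N-]1 | intermediate (not isolated)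
4 | (4S)-4-benzyl-3-[(2E)-but-2-enoyl]-1,3-oxazolidin-2-one | C/C=C/C(=O)N1[C@@H](Cc2ccccc2)COC1=O | intermediate
5 | 4-(benzyloxy)-3-methoxybenzaldehyde (O-benzylvanillin) | COc1cc(C=O)ccc1OCc1ccccc1 | starting material
6 | (4S)-4-benzyl-3-[(1Z)-1-(dibutylboranyloxy)buta-1,3-dien-1-yl]-1,3-oxazolidin-2-one (boron dienolate) | C=C/C=C(\OB(CCCC)CCCC)N1[C@@H](Cc2ccccc2)COC1=O | intermediate (not isolated)
7 | O-dibutylboranyl derivative of 8 (boron aldolate) | COc1cc([C@@H](OB(CCCC)CCCC)[C@H](C=C)C(=O)N2[C@@H](Cc3ccccc3)COC2=O)ccc1OCc1ccccc1 | intermediate (not isolated)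
8 | (4S)-4-benzyl-3-{(2S)-2-[(S)-[4-(benzyloxy)-3-methoxyphenyl](hydroxy)methyl]but-3-enoyl}-1,3-oxazolidin-2-one | COc1cc([C@@H](O)[C@H](C=C)C(=O)N2[C@@H](Cc3ccccc3)COC2=O)ccc1OCc1ccccc1 | intermediate
9 | (1S,2R)-1-[4-(benzyloxy)-3-methoxyphenyl]-2-ethenylpropane-1,3-diol | COc1cc([C@@H](O)[C@@H](CO)C=C)ccc1OCc1ccccc1 | intermediate
10 | (1S,2R)-1-[4-(benzyloxy)-3-methoxyphenyl]-2-{[(tert-butyldimethylsilyl)oxy]methyl}but-3-en-1-ol | COc1cc([C@@H](O)[C@@H](CO[Si](C)(C)C(C)(C)C)C=C)ccc1OCc1ccccc1 | intermediate
11 | 2-ethenyl-4,4,5,5-tetramethyl-1,3,2-dioxaborolane (vinylboronic acid pinacol ester) | C=CB1OC(C)(C)C(C)(C)O1 | starting material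
12 | (1S,2R,3E)-1-[4-(benzyloxy)-3-methoxyphenyl]-2-{[(tert-butyldimethylsilyl)oxy]methyl}-4-(4,4,5,5-tetramethyl-1,3,2-dioxaborolan-2-yl)but-3-en-1-ol | COc1cc([C@@H](O)[C@@H](CO[Si](C)(C)C(C)(C)C)/C=C/B2OC(C)(C)C(C)(C)O2)ccc1OCc1ccccc1 | intermediate
13 | methyl 2-(4-hydroxy-3-methoxyphenyl)acetate (methyl homovanillate) | COC(=O)Cc1ccc(O)c(OC)c1 | starting material
14 | methyl 2-[4-(benzyloxy)-3-methoxyphenyl]acetate | COC(=O)Cc1ccc(OCc2ccccc2)c(OC)c1 | intermediate
15 | methyl 2-[4-(benzyloxy)-3-methoxyphenyl]-2-diazoacetate | COC(=O)C(=[N+]=[N-])c1ccc(OCc2ccccc2)c(OC)c1 | intermediate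
16 | methyl (2RS)-2-aryl-2-{[(1S,2R,3E)-1-aryl-2-(silyloxymethyl)-4-(pinacolboryl)but-3-en-1-yl]oxy}acetate, aryl = 4-(benzyloxy)-3-methoxyphenyl, silyl = tert-butyldimethylsilyl (full name in step 8; ester-bearing carbon unassigned, both epimers) | COc1cc([C@@H](OC(C(=O)OC)c2ccc(OCc3ccccc3)c(OC)c2)[C@@H](CO[Si](C)(C)C(C)(C)C)/C=C/B2OC(C)(C)C(C)(C)O2)ccc1OCc1ccccc1 | intermediate
17 | lithium salt of acid 18 (both epimers) | COc1cc([C@@H](OC(C(=O)[O-])c2ccc(OCc3ccccc3)c(OC)c2)[C@@H](CO[Si](C)(C)C(C)(C)C)/C=C/B2OC(C)(C)C(C)(C)O2)ccc1OCc1ccccc1.[Li+] | intermediate (not isolated)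
18 | (2RS)-2-aryl-2-{[(1S,2R,3E)-1-aryl-2-(silyloxymethyl)-4-(pinacolboryl)but-3-en-1-yl]oxy}acetic acid (full name in step 9; both epimers) | COc1cc([C@@H](OC(C(=O)O)c2ccc(OCc3ccccc3)c(OC)c2)[C@@H](CO[Si](C)(C)C(C)(C)C)/C=C/B2OC(C)(C)C(C)(C)O2)ccc1OCc1ccccc1 | intermediate (key-step precursor)
19 | (2S,3R,4S,5R)-2,5-bis[4-(benzyloxy)-3-methoxyphenyl]-3-{[(tert-butyldimethylsilyl)oxy]methyl}-4-[(4,4,5,5-tetramethyl-1,3,2-dioxaborolan-2-yl)methyl]oxolane | COc1cc([C@H]2O[C@@H](c3ccc(OCc4ccccc4)c(OC)c3)[C@@H](CB3OC(C)(C)C(C)(C)O3)[C@@H]2CO[Si](C)(C)C(C)(C)C)ccc1OCc1ccccc1 | intermediate (key-step product)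
20 | (2S,3R,4R,5R)-2,5-bis[4-(benzyloxy)-3-methoxyphenyl]-3-{[(tert-butyldimethylsilyl)oxy]methyl}-4-(hydroxymethyl)oxolane | COc1cc([C@H]2O[C@@H](c3ccc(OCc4ccccc4)c(OC)c3)[C@@H](CO)[C@@H]2CO[Si](C)(C)C(C)(C)C)ccc1OCc1ccccc1 | intermediate
21 | [(2S,3R,4R,5R)-2,5-bis[4-(benzyloxy)-3-methoxyphenyl]oxolane-3,4-diyl]dimethanol | COc1cc([C@H]2O[C@@H](c3ccc(OCc4ccccc4)c(OC)c3)[C@@H](CO)[C@@H]2CO)ccc1OCc1ccccc1 | intermediate
22 | [(2S,3R,4R,5R)-2,5-bis(4-hydroxy-3-methoxyphenyl)oxolane-3,4-diyl]dimethanol | COc1cc([C@H]2O[C@@H](c3ccc(O)c(OC)c3)[C@@H](CO)[C@@H]2CO)ccc1O | target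

Total step count: 13. Longest linear sequence: 11 steps (steps 1–5 and 8–13); steps 6 and 7 form the two-step side branch that joins at step 8.

Steps most likely to fail

Step 10. The stabilised C5 radical may close slowly, so that dimerisation or oxidation to the oxocarbenium ion competes, and discrimination between the two faces of the radical at C5 may be low. The fallback replaces oxidative carboxylate activation and radical–polar crossover by reductive activation of a redox-active ester with hydrogen-atom transfer as the terminating event. It sets out from acid 18, which with N-hydroxyphthalimide, N,N'-diisopropylcarbodiimide and catalytic DMAP in CH2Cl2 would give the N-(acyloxy)phthalimide F1. Irradiation of F1 with blue light in the presence of Ru(bpy)3(PF6)2 and Hantzsch ester in CH2Cl2 at −20 °C should cause single-electron reduction, fragmentation to the same C5 radical, 5-exo closure and hydrogen-atom transfer from the dihydropyridine to the α-boryl radical. This variant needs neither base nor oxidant and can be run colder; it comes back to the route at 19.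

Step 8. The carbenoid may be consumed by dimerisation, by cyclopropanation of the alkenylboronate or by insertion into traces of water before the hindered secondary hydroxyl intercepts it. The fallback forms the same O1–C5 bond by substitution instead of carbene insertion. It sets out from diazo ester 15, which with 48% aqueous HBr in CH2Cl2 at 0 °C would give methyl (2RS)-2-bromo-2-[4-(benzyloxy)-3-methoxyphenyl]acetate F2. Alcohol 12 would then be alkylated with F2 in a Purdie-type etherification (Ag2O, 4 Å MS, CH2Cl2, dark, rt), in which silver-assisted ionisation of the activated benzylic bromide makes the ether without strong base and so without silyl migration. The fallback comes back to the route at 16, again as both epimers.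

Step 5. Productive metathesis may be slow because the allylic carbon of the alkene is branched, so that alkene isomerisation or catalyst decomposition takes over. The fallback builds the alkenylboronate by carbonyl olefination. It sets out from 10, whose vinyl group would be cleaved under Lemieux–Johnson conditions (catalytic OsO4, NaIO4, 2,6-lutidine, dioxane–H2O) to (2R,3S)-3-[4-(benzyloxy)-3-methoxyphenyl]-2-{[(tert-butyldimethylsilyl)oxy]methyl}-3-hydroxypropanal F3, used crude to avoid epimerisation. Takai-type olefination of F3 with CrCl2, 2-(dichloromethyl)-4,4,5,5-tetramethyl-1,3,2-dioxaborolane and LiI in THF at rt should give the (E)-alkenylboronate, coming back to the route at 12.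

Further compounds
F1 | step 10 | 1,3-dioxoisoindolin-2-yl ester of acid 18 (N-(acyloxy)phthalimide, both epimers) | COc1cc([C@@H](OC(C(=O)ON2C(=O)c3ccccc3C2=O)c2ccc(OCc3ccccc3)c(OC)c2)[C@@H](CO[Si](C)(C)C(C)(C)C)/C=C/B2OC(C)(C)C(C)(C)O2)ccc1OCc1ccccc1
F2 | step 8 | methyl (2RS)-2-bromo-2-[4-(benzyloxy)-3-methoxyphenyl]acetate | COC(=O)C(Br)c1ccc(OCc2ccccc2)c(OC)c1
F3 | step 5 | (2R,3S)-3-[4-(benzyloxy)-3-methoxyphenyl]-2-{[(tert-butyldimethylsilyl)oxy]methyl}-3-hydroxypropanal | COc1cc([C@@H](O)[C@@H](CO[Si](C)(C)C(C)(C)C)C=O)ccc1OCc1ccccc1
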